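**Strategy.** The plan cuts the 1,2-dioxolane (O1–O2–C3–C4–C5) at C4–C5 and C3–O2. The feature used is that C4 is an unsubstituted CH2 between the two fully substituted carbons C3 and C5. A ketone-derived peroxycarbenium ion (C5–O1–O2) can therefore be intercepted by the CH2 end of a 1,1-disubstituted alkene (C4=C3). One catalytic asymmetric [3+2] annulation should build the ring, both new bonds and both quaternary stereocentres. Its precursor is an acyclic methoxy triethylsilylperoxy ketal of an 11-silyloxyundecan-2-one, paired with methyl 3-methylbut-3-enoate. The triene is attached afterwards by olefination, because it would not survive the cationic step.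

Key step: step 5

Remark: the perketal carbon of 5 and 6 is used racemic because it becomes planar on ionisation; (3S,5R) places the two ring methyl groups trans; which catalyst enantiomer gives the (3S,5R) series has to be found by screening.

**Step 1**
Reactants: 1 8-bromooctan-1-ol
Product: 2 (8-bromooctyloxy)(tert-butyl)diphenylsilane
Conditions: TBDPSCl, imidazole, DMF, 0 °C → rt
Reagents that add atoms: tert-butyl(chloro)diphenylsilane, CC(C)(C)[Si](Cl)(c1ccccc1)c1ccccc1
Why: Imidazole-promoted silylation of the primary alcohol (silyl ether formation) leaves the primary bromide untouched and installs an ether expected to tolerate Grignard reagents, ozone and Lewis acids later on.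

**Step 2**
Reactants: 2 (8-bromooctyloxy)(tert-butyl)diphenylsilane; 3 2-methylallylmagnesium chloride
Product: 4 tert-butyl[(10-methylundec-10-en-1-yl)oxy]diphenylsilane
Conditions: Li2CuCl4 (3 mol %), THF, −20 °C → rt
Reagents that add atoms: none
Why: Copper-catalysed sp3–sp3 cross-coupling of an allylic Grignard reagent with a primary alkyl bromide should join the methallyl unit to the chain, and since the methallyl group is symmetric toward allylic transposition only one alkene can result.

**Step 3**
Reactants: 4 tert-butyl[(10-methylundec-10-en-1-yl)oxy]diphenylsilane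
Product: 5 tert-butyl[(10-hydroperoxy-10-methoxyundecyl)oxy]diphenylsilane (racemic)
Conditions: O3, CH2Cl2/MeOH (3:1), −78 °C (indicator dye to stop at the end point); N2 purge, concentrate cold, no reductant
Reagents that add atoms: ozone, [O-][O+]=O; methanol, CO
Why: Ozonolysis in methanol, in which the primary ozonide of a 1,1-dialkyl alkene should fragment mainly to formaldehyde and the dialkyl carbonyl oxide, the latter being trapped by methanol as the α-methoxy hydroperoxide with the O–O bond kept because no reductant is added.

**Step 4**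
Reactants: 5 tert-butyl[(10-hydroperoxy-10-methoxyundecyl)oxy]diphenylsilane
Product: 6 tert-butyl{[10-methoxy-10-(triethylsilylperoxy)undecyl]oxy}diphenylsilane (racemic)
Conditions: Et3SiCl, imidazole, DMF, 0 °C
Reagents that add atoms: chlorotriethylsilane, CC[Si](Cl)(CC)CC
Why: O-silylation of the hydroperoxide, the only acidic OH present, under mildly basic conditions that should not ionise the ketal.

**Step 5**
Reactants: 6 tert-butyl{[10-methoxy-10-(triethylsilylperoxy)undecyl]oxy}diphenylsilane; 7 methyl 3-methylbut-3-enoate
Product: 9 methyl 2-[(3S,5R)-5-{9-[(tert-butyldiphenylsilyl)oxy]nonyl}-3,5-dimethyl-1,2-dioxolan-3-yl]acetate, via peroxycarbenium ion 8 (not isolated)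
Conditions: Et3Si–IDPi (5 mol %; confined BINOL-derived imidodiphosphorimidate acid silylated beforehand with allyltriethylsilane), 7 (3 equiv), toluene, −78 °C → −60 °C
Reagents that add atoms: none
Why: Proposed new method: the silylated imidodiphosphorimidate passes Et3Si+ to the methoxy oxygen of 6, Et3SiOMe departs and peroxycarbenium ion 8 remains as a contact ion pair with the confined chiral anion; the CH2 terminus of 7 then adds to C5 to leave a tertiary carbenium ion at C3, the silylated peroxide oxygen O2 collapses onto it, and the silyl group returns to the anion so that the catalyst turns over. The closest known reaction is the racemic SnCl4-promoted [3+2] annulation of triethylsilylperoxy ketals with 1,1-disubstituted alkenes, and the control element is extrapolated from silylium imidodiphosphorimidate catalysis of additions to oxocarbenium-type ions, where such anions can tell methyl from a larger alkyl group. The 1,2-dioxolane is closed stepwise, by intermolecular C4–C5 bond formation followed by a five-membered cation–oxygen collapse that forms C3–O2 and breaks no π bond. C5 (R) is set by the face of the peroxycarbenium ion left open by the anion, which must distinguish methyl from the long chain; C3 (S) is set at ring closure by the conformation in which the chiral pocket holds the C3 cation, placing the C3 methyl trans to the C5 methyl. Regiochemistry is secured by the substrates themselves (both cationic centres are tertiary, the ester could reach C3 only through a four-membered ring, and no other π nucleophile is present), whereas enantio- and diastereoselectivity rest entirely on the catalyst.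

**Step 6**
Reactants: 9 methyl 2-[(3S,5R)-5-{9-[(tert-butyldiphenylsilyl)oxy]nonyl}-3,5-dimethyl-1,2-dioxolan-3-yl]acetate
Product: 10 methyl 2-[(3S,5R)-5-(9-hydroxynonyl)-3,5-dimethyl-1,2-dioxolan-3-yl]acetate
Conditions: Bu4NF, AcOH (1:1), THF, 0 °C → rt
Reagents that add atoms: none
Why: Fluoride-induced desilylation buffered with acetic acid, so that the methyl ester and the di-tertiary peroxide (no hydrogen on either peroxide carbon, hence no Kornblum–DeLaMare fragmentation) should remain intact.

**Step 7**
Reactants: 10 methyl 2-[(3S,5R)-5-(9-hydroxynonyl)-3,5-dimethyl-1,2-dioxolan-3-yl]acetate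
Product: 11 methyl 2-[(3S,5R)-3,5-dimethyl-5-(9-oxononyl)-1,2-dioxolan-3-yl]acetate
Conditions: Dess–Martin periodinane, CH2Cl2, 0 °C → rt
Reagents that add atoms: none
Why: Dess–Martin oxidation of the primary alcohol to the aldehyde under neutral, non-reducing conditions that dialkyl peroxides tolerate.

**Step 8**
Reactants: 12 (2E,4E)-hepta-2,4-dienal
Product: 13 (2E,4E)-hepta-2,4-dien-1-ol
Conditions: NaBH4, CeCl3·7H2O, MeOH, 0 °C
Reagents that add atoms: none
Why: Luche 1,2-reduction delivers hydride to the carbonyl carbon only, so both E double bonds are carried over.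

**Step 9**
Reactants: 13 (2E,4E)-hepta-2,4-dien-1-ol
Product: 14 (2E,4E)-1-bromohepta-2,4-diene
Conditions: PBr3, Et2O, −10 °C → 0 °C; used without delay
Reagents that add atoms: phosphorus tribromide, BrP(Br)Br
Why: Bromide displaces the phosphite ester of the primary dienylic alcohol (SN2) at low temperature, and the fully conjugated primary (E,E) bromide is also the thermodynamically preferred allylic isomer.

**Step 10**
Reactants: 14 (2E,4E)-1-bromohepta-2,4-diene
Product: 15 diethyl [(2E,4E)-hepta-2,4-dien-1-yl]phosphonate
Conditions: P(OEt)3 (neat), 110 °C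
Reagents that add atoms: triethyl phosphite, CCOP(OCC)OCC
Why: Michaelis–Arbuzov reaction, in which the phosphite attacks the primary carbon and bromide dealkylates the phosphonium salt while volatile bromoethane leaves the mixture.

**Step 11**
Reactants: 11 methyl 2-[(3S,5R)-3,5-dimethyl-5-(9-oxononyl)-1,2-dioxolan-3-yl]acetate; 15 diethyl [(2E,4E)-hepta-2,4-dien-1-yl]phosphonate
Product: 17 methyl 2-[(3S,5R)-5-[(9E,11E,13E)-hexadeca-9,11,13-trien-1-yl]-3,5-dimethyl-1,2-dioxolan-3-yl]acetate, via lithiated phosphonate 16 (not isolated)
Conditions: 15, n-BuLi, THF, −78 °C; then 11, −78 °C → rt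
Reagents that add atoms: none
Why: Horner–Wadsworth–Emmons olefination with a preformed allyl-stabilised phosphonate carbanion, so that 11 never meets free strong base; reversible addition and elimination through the less crowded oxaphosphetane should make the new C9=C10 bond E while the two existing E alkenes are carried over, and addition to the aldehyde should outrun any reaction at the hindered ester or the peroxide.

**Step 12**
Reactants: 17 methyl 2-[(3S,5R)-5-[(9E,11E,13E)-hexadeca-9,11,13-trien-1-yl]-3,5-dimethyl-1,2-dioxolan-3-yl]acetate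
Product: 19 2-[(3S,5R)-5-[(9E,11E,13E)-hexadeca-9,11,13-trien-1-yl]-3,5-dimethyl-1,2-dioxolan-3-yl]acetic acid, via lithium carboxylate 18 (not isolated)
Conditions: LiOH·H2O, THF/MeOH/H2O, 0 °C → rt; then 1 M HCl to pH 3–4, 0 °C
Reagents that add atoms: lithium hydroxide, [Li+].[OH-]
Why: Saponification of the methyl ester (acyl substitution by hydroxide) followed by mild acidification; C3 and C5 are quaternary and cannot epimerise, and hydroxide is too weak a base to enolise the ester and open the ring by β-elimination.

**Compound list**

1 | 8-bromooctan-1-ol | OCCCCCCCCBr | starting material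
2 | (8-bromooctyloxy)(tert-butyl)diphenylsilane | CC(C)(C)[Si](c1ccccc1)(c1ccccc1)OCCCCCCCCBr | intermediate
3 | 2-methylallylmagnesium chloride | CC(=C)C[Mg]Cl | starting material
4 | tert-butyl[(10-methylundec-10-en-1-yl)oxy]diphenylsilane | CC(=C)CCCCCCCCCO[Si](c1ccccc1)(c1ccccc1)C(C)(C)C | intermediate
5 | tert-butyl[(10-hydroperoxy-10-methoxyundecyl)oxy]diphenylsilane (racemic) | CC(C)(C)[Si](c1ccccc1)(c1ccccc1)OCCCCCCCCCC(C)(OC)OO | intermediate
6 | tert-butyl{[10-methoxy-10-(triethylsilylperoxy)undecyl]oxy}diphenylsilane (racemic) | CC(C)(C)[Si](c1ccccc1)(c1ccccc1)OCCCCCCCCCC(C)(OC)OO[Si](CC)(CC)CC | intermediate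
7 | methyl 3-methylbut-3-enoate | C=C(C)CC(=O)OC | starting material
8 | peroxycarbenium ion, paired with the chiral imidodiphosphorimidate anion (cation shown) | CC(=[O+]O[Si](CC)(CC)CC)CCCCCCCCCO[Si](c1ccccc1)(c1ccccc1)C(C)(C)C | intermediate
9 | methyl 2-[(3S,5R)-5-{9-[(tert-butyldiphenylsilyl)oxy]nonyl}-3,5-dimethyl-1,2-dioxolan-3-yl]acetate | CC(C)(C)[Si](c1ccccc1)(c1ccccc1)OCCCCCCCCC[C@]1(C)C[C@@](C)(CC(=O)OC)OO1 | intermediate
10 | methyl 2-[(3S,5R)-5-(9-hydroxynonyl)-3,5-dimethyl-1,2-dioxolan-3-yl]acetate | OCCCCCCCCC[C@]1(C)C[C@@](C)(CC(=O)OC)OO1 | intermediate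
11 | methyl 2-[(3S,5R)-3,5-dimethyl-5-(9-oxononyl)-1,2-dioxolan-3-yl]acetate | O=CCCCCCCCC[C@]1(C)C[C@@](C)(CC(=O)OC)OO1 | intermediate
12 | (2E,4E)-hepta-2,4-dienal | CC/C=C/C=C/C=O | starting material
13 | (2E,4E)-hepta-2,4-dien-1-ol | CC/C=C/C=C/CO | intermediate
14 | (2E,4E)-1-bromohepta-2,4-diene | CC/C=C/C=C/CBr | intermediate
15 | diethyl [(2E,4E)-hepta-2,4-dien-1-yl]phosphonate | CC/C=C/C=C/CP(=O)(OCC)OCC | intermediate
16 | lithiated phosphonate (lithium salt of the carbanion of 15) | CC/C=C/C=C/[CH-]P(=O)(OCC)OCC.[Li+] | intermediate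
17 | methyl 2-[(3S,5R)-5-[(9E,11E,13E)-hexadeca-9,11,13-trien-1-yl]-3,5-dimethyl-1,2-dioxolan-3-yl]acetate | CC/C=C/C=C/C=C/CCCCCCCC[C@]1(C)C[C@@](C)(CC(=O)OC)OO1 | intermediate
18 | lithium 2-[(3S,5R)-5-[(9E,11E,13E)-hexadeca-9,11,13-trien-1-yl]-3,5-dimethyl-1,2-dioxolan-3-yl]acetate | CC/C=C/C=C/C=C/CCCCCCCC[C@]1(C)C[C@@](C)(CC(=O)[O-])OO1.[Li+] | intermediate
19 | 2-[(3S,5R)-5-[(9E,11E,13E)-hexadeca-9,11,13-trien-1-yl]-3,5-dimethyl-1,2-dioxolan-3-yl]acetic acid | CC/C=C/C=C/C=C/CCCCCCCC[C@]1(C)C[C@@](C)(CC(=O)O)OO1 | target

**Step count.** Total: 12 steps. Longest linear sequence: 9 steps (steps 1–7, 11 and 12); steps 8–10 form the three-step phosphonate branch.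

**Steps most likely to fail**

Step 5. The ion pair may discriminate poorly between the two faces of the peroxycarbenium ion (methyl against the long chain at C5) or between the two senses of ring closure at C3. The C3 cation may also lose a proton to give open-chain unsaturated peroxides, and the ester carbonyl may sequester the silylium catalyst. Fallback, setting out from 6 and 7: the established Lewis-acid version (SnCl4, CH2Cl2, −78 °C) should give methyl 2-[5-{9-[(tert-butyldiphenylsilyl)oxy]nonyl}-3,5-dimethyl-1,2-dioxolan-3-yl]acetate as all four stereoisomers F1. Stereocontrol is then replaced by separation: silica chromatography to isolate the trans-dimethyl racemate, then preparative HPLC on a polysaccharide chiral stationary phase. The (3S,5R) enantiomer, assigned by vibrational circular dichroism or by comparing the rotation of derived 19 with the natural product, re-enters the route as 9.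

Step 11. The new double bond may form with incomplete E selectivity. Proton transfer from the ester or aldehyde α-CH2 to the phosphonate anion could also trigger β-elimination and ring opening. Fallback, setting out from alcohol 10: a Mitsunobu reaction with 1-phenyl-1H-tetrazole-5-thiol (PPh3, DIAD, THF) would give methyl 2-[(3S,5R)-3,5-dimethyl-5-{9-[(1-phenyl-1H-tetrazol-5-yl)sulfanyl]nonyl}-1,2-dioxolan-3-yl]acetate F2. Oxidation (H2O2, catalytic (NH4)6Mo7O24·4H2O, EtOH) would give methyl 2-[(3S,5R)-3,5-dimethyl-5-{9-[(1-phenyl-1H-tetrazol-5-yl)sulfonyl]nonyl}-1,2-dioxolan-3-yl]acetate F3. A Julia–Kocienski olefination of F3 with dienal 12 (KN(SiMe3)2 added to the mixture of both in DME at −60 °C) forms C9=C10 with reversed polarity and returns to the route at 17. This fallback also makes steps 7–10 unnecessary.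

Step 3. The primary ozonide may partition toward formaldehyde O-oxide and the ketone, and excess ozone may attack the silyl phenyl rings, eroding the supply of 5. Fallback, setting out from alkene 4: ozonolysis with reductive work-up (O3, CH2Cl2, −78 °C; then PPh3) gives 11-[(tert-butyldiphenylsilyl)oxy]undecan-2-one F4. A Wittig reaction with methoxymethylenetriphenylphosphorane (Ph3P(Cl)CH2OMe, KN(SiMe3)2, THF) gives the enol ether tert-butyl[(11-methoxy-10-methylundec-10-en-1-yl)oxy]diphenylsilane F5 as an E/Z mixture of no consequence. Ozonolysis of F5 in CH2Cl2/MeOH at −78 °C fragments by the known enol-ether preference to methyl formate and the wanted ketone O-oxide, whose trapping by methanol returns to the route at 5.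

**Further compounds**

F1 | step 5 | methyl 2-[5-{9-[(tert-butyldiphenylsilyl)oxy]nonyl}-3,5-dimethyl-1,2-dioxolan-3-yl]acetate (mixture of all four stereoisomers) | CC(C)(C)[Si](c1ccccc1)(c1ccccc1)OCCCCCCCCCC1(C)CC(C)(CC(=O)OC)OO1
F2 | step 11 | methyl 2-[(3S,5R)-3,5-dimethyl-5-{9-[(1-phenyl-1H-tetrazol-5-yl)sulfanyl]nonyl}-1,2-dioxolan-3-yl]acetate | c1ccc(cc1)-n2nnnc2SCCCCCCCCC[C@]3(C)C[C@@](C)(CC(=O)OC)OO3
F3 | step 11 | methyl 2-[(3S,5R)-3,5-dimethyl-5-{9-[(1-phenyl-1H-tetrazol-5-yl)sulfonyl]nonyl}-1,2-dioxolan-3-yl]acetate | c1ccc(cc1)-n2nnnc2S(=O)(=O)CCCCCCCCC[C@]3(C)C[C@@](C)(CC(=O)OC)OO3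
F4 | step 3 | 11-[(tert-butyldiphenylsilyl)oxy]undecan-2-one | CC(=O)CCCCCCCCCO[Si](c1ccccc1)(c1ccccc1)C(C)(C)C
F5 | step 3 | tert-butyl[(11-methoxy-10-methylundec-10-en-1-yl)oxy]diphenylsilane (E/Z mixture) | COC=C(C)CCCCCCCCCO[Si](c1ccccc1)(c1ccccc1)C(C)(C)C
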